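**Plan**
Cuts: first the O–S bond of the 3-sulfate and the two temporary O-groups (3-pivalate, 3'-benzyl). Next, ring A at C8–C8a and C4a–C5. Last, ring C, through an Achmatowicz ring expansion, back to a 2-furyl carbinol whose C2–C3 bond comes from a furyllithium and an aldehyde.
Enabling feature: ring A carries a 5-OH peri to the C4 carbonyl and a 7-OMe. This 1,3-dioxygenation maps onto a 1,1,3-trioxygenated butadiene, and the C4a–C8a edge of ring A is the C5=C6 bond of a 4-pyranone (ring C).
Forward order: ring B is bought in O-benzylisovanillin, ring C arises from 3,4-dibromofuran, and ring A is closed last by the diene annulation. Methanolysis, sulfation and hydrogenolysis follow.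
Bromine logic: furan C3–Br becomes the C4 carbonyl and furan C4–Br becomes the pyranone C5–Br. No electrophilic bromination therefore has to be run next to electron-rich ring B.
Stereochemistry: the target has no stereocentre. All transient sp3 centres are racemic and are erased.

Key step: step 6

Assumption: the target is taken as the free hydrogen sulfate as drawn. Because such acids hydrolyse themselves, the sulfate is carried as its triethylammonium salt and the proton form is released only in the last operation.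

**Step 1**
Reactants: 1 3,4-dibromofuran; 2 3-(benzyloxy)-4-methoxybenzaldehyde
Product: 4 (3,4-dibromofuran-2-yl)[3-(benzyloxy)-4-methoxyphenyl]methanol (racemic), via 3,4-dibromo-2-furyllithium 3 (not isolated)
Conditions: 1, LiN(i-Pr)2 (LDA, 1.05 equiv), THF, −78 °C; then 2, −78 °C; aq NH4Cl
Reagents that add atoms: none
Why: An amide base deprotonates the furan α-position next to oxygen and bromine (directed α-lithiation, no halogen–metal exchange), and 1,2-addition of the furyllithium to the aldehyde gives the carbinol, whose new centre is racemic and is erased in step 3.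

**Step 2**
Reactants: 4 (3,4-dibromofuran-2-yl)[3-(benzyloxy)-4-methoxyphenyl]methanol
Product: 5 2-[3-(benzyloxy)-4-methoxyphenyl]-4,5-dibromo-6-hydroxy-2H-pyran-3(6H)-one (racemic mixture of diastereomers)
Conditions: mCPBA (1.3 equiv), CH2Cl2, 0 °C to rt
Reagents that add atoms: 3-chloroperoxybenzoic acid (mCPBA), OOC(=O)c1cccc(Cl)c1
Why: The Achmatowicz rearrangement (peracid oxidation of the furfuryl alcohol and ring expansion) moves furan C3 and C4 with their bromines to pyranone C4 and C5, a halogen-free oxidant leaves ring B and the benzyl ether untouched, and the unselective anomeric centre is of no consequence.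

**Step 3**
Reactants: 5 2-[3-(benzyloxy)-4-methoxyphenyl]-4,5-dibromo-6-hydroxy-2H-pyran-3(6H)-one
Product: 7 2-[3-(benzyloxy)-4-methoxyphenyl]-5-bromo-3-hydroxy-4H-pyran-4-one, via dibromohydroxypyrylium hydrogen sulfate 6 (not isolated)
Conditions: 1 M aq H2SO4–1,4-dioxane, 80 °C
Reagents that add atoms: water, O
Why: This is the maltol-type hydrolytic aromatisation known for 4-halo-6-hydroxy-2H-pyran-3(6H)-ones, in which acid enolises C2–H and ionises the anomeric hydroxyl to the aryl-stabilised pyrylium ion 6, water adds reversibly at C2 and C6 but irreversibly at the bromine-bearing γ-carbon C4 with loss of HBr, and the C5 bromine stays because a β-carbon of a pyrylium ion is not electrophilic, while dilute acid spares the aryl benzyl ether.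

**Step 4**
Reactants: 7 2-[3-(benzyloxy)-4-methoxyphenyl]-5-bromo-3-hydroxy-4H-pyran-4-one
Product: 8 2-[3-(benzyloxy)-4-methoxyphenyl]-5-bromo-4-oxo-4H-pyran-3-yl pivalate
Conditions: t-BuCOCl (1.2 equiv), Et3N (1.5 equiv), DMAP (cat.), CH2Cl2, 0 °C
Reagents that add atoms: pivaloyl chloride, CC(C)(C)C(=O)Cl
Why: DMAP-catalysed O-acylation of the only free hydroxyl, the acidic enolic 3-OH, gives an enol pivalate that lowers the electron density of ring C, resists the silyl triflate and amidine base of step 6, and can later be removed without touching the benzyl ether.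

**Step 5**
Reactants: 9 methyl (E)-3-methoxybut-2-enoate
Product: 11 (1Z)-1,3-dimethoxy-1-(trimethylsilyloxy)buta-1,3-diene (Brassard diene), via lithium dienolate 10 (not isolated)
Conditions: LiN(i-Pr)2 (LDA, 1.1 equiv), THF, −78 °C; Me3SiCl, −78 °C to rt; pentane, filtration, distillation
Reagents that add atoms: chlorotrimethylsilane, C[Si](C)(C)Cl
Why: γ-Deprotonation of the vinylogous carbonate and O-silylation of the extended ester dienolate is the standard preparation of this diene, and the ketene acetal geometry does not matter because that carbon becomes aromatic C5.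

**Step 6**
Reactants: 8 2-[3-(benzyloxy)-4-methoxyphenyl]-5-bromo-4-oxo-4H-pyran-3-yl pivalate; 11 (1Z)-1,3-dimethoxy-1-(trimethylsilyloxy)buta-1,3-diene
Product: 16 2-[3-(benzyloxy)-4-methoxyphenyl]-5-hydroxy-7-methoxy-4-oxo-4H-chromen-3-yl pivalate, via silyloxypyrylium triflate 12 (not isolated), via silyl enol ether adduct 13 (not isolated), via bromoketone 14 (not isolated), via pyranonyl methoxybutenoate 15 (not isolated)
Conditions: one flask: TMSOTf (1.2 equiv), CH2Cl2, 0 °C to rt; 11 (1.5 equiv), −78 to 0 °C; then MeOH (3 equiv), DBU (6 equiv), 0 to 40 °C; 1 M HCl work-up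
Reagents that add atoms: none
Why: Proposed new method: TMSOTf silylates the C4 carbonyl oxygen of 8 to the 4-silyloxypyrylium salt 12, and the unsubstituted nucleophilic terminus of diene 11 attacks its free α-carbon C6 (the β-carbon of the bromoenone, future C8a) in a vinylogous Mukaiyama–Michael addition that forms C8–C8a and leaves silyl enol ether 13. Methanol and DBU unmask bromoketone 14, which loses HBr as 3-bromochromanones do on the way to chromones, and the doubly vinylogous CH2 of the resulting pyranone 15 is deprotonated so that pyranone C5 (future C4a) attacks the ester carbon (future C5) in a 6-(enolexo)-exo-trig Claisen closure of ring A, after which loss of methanol and enolisation give the chelated phenol; overall this is a stepwise (4+2) benzannulation with loss of HBr and MeOH. The closest known reaction types are the Brassard diene annulation of haloquinones, the silyl triflate-triggered addition of silyl ketene acetals and 1,3-bis(silyloxy)dienes to chromones through 4-silyloxybenzopyrylium salts, and the Diels–Alder reactions of 3-acyl- and 3-sulfinylchromones, none of which has been carried through to a benzene ring on a monocyclic 4-pyranone. No stereocentre is kept, since the sp3 carbons of 13 and 14 are racemic and become aromatic. Site selectivity (C6 against C2 of the pyrylium ion) is secured by the aryl group, which blocks C2 and delocalises its charge, and the orientation is secured by the polarity of the diene together with the bromine at C5, so that the ester oxygen ends as the 5-hydroxyl peri to C4=O and the enol ether methoxyl at C7. The bromine also supplies the oxidation level, so that aromatisation runs through loss of HBr and the C8a–O1 bond of ring C is kept rather than β-eliminated.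

**Step 7**
Reactants: 16 2-[3-(benzyloxy)-4-methoxyphenyl]-5-hydroxy-7-methoxy-4-oxo-4H-chromen-3-yl pivalate
Product: 17 2-[3-(benzyloxy)-4-methoxyphenyl]-3,5-dihydroxy-7-methoxy-4H-chromen-4-one (3'-O-benzylombuin)
Conditions: K2CO3 (1.5 equiv), MeOH–THF, 0 °C to rt; 1 M HCl to pH 4
Reagents that add atoms: none
Why: Base-mediated transesterification (methanolysis) removes the activated enol pivalate at O3, while the benzyl and methyl ethers are inert to carbonate and the 5-hydroxyl, hydrogen-bonded to C4=O, is only deprotonated and returned on acidification.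

**Step 8**
Reactants: 17 2-[3-(benzyloxy)-4-methoxyphenyl]-3,5-dihydroxy-7-methoxy-4H-chromen-4-one
Product: 18 triethylammonium 2-[3-(benzyloxy)-4-methoxyphenyl]-5-hydroxy-7-methoxy-4-oxo-4H-chromen-3-yl sulfate
Conditions: SO3·NEt3 (3 equiv), Et3N (2 equiv), DMF, 40 °C; Sephadex LH-20 (MeOH)
Reagents that add atoms: sulfur trioxide–triethylamine complex, CC[N+](CC)(CC)S(=O)(=O)[O-]
Why: O-Sulfation with a sulfur trioxide–amine complex, the standard method for flavonol sulfates, should occur at the more acidic and accessible 3-hydroxyl because the 5-hydroxyl is locked in a six-membered hydrogen bond to C4=O and the 3'-oxygen is benzylated, and the sulfate ester is stable as its triethylammonium salt.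

**Step 9**
Reactants: 18 triethylammonium 2-[3-(benzyloxy)-4-methoxyphenyl]-5-hydroxy-7-methoxy-4-oxo-4H-chromen-3-yl sulfate
Product: 20 ombuin 3-O-sulfate (5-hydroxy-2-(3-hydroxy-4-methoxyphenyl)-7-methoxy-4-oxo-4H-chromen-3-yl hydrogen sulfate), via triethylammonium ombuin 3-sulfate 19 (not isolated)
Conditions: H2 (1 atm), 10% Pd/C, MeOH, rt; filtration; Dowex 50W-X8 (H+ form), MeOH–H2O, 0 °C; lyophilisation
Reagents that add atoms: none
Why: Catalytic hydrogenolysis cleaves the aryl benzyl ether under neutral conditions that sulfate monoester salts and the chromone C2=C3 bond tolerate, and cold cation exchange then replaces triethylammonium by a proton to give the acid form as drawn.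

**Compound list**
1 | 3,4-dibromofuran | Brc1cocc1Br | starting material
2 | 3-(benzyloxy)-4-methoxybenzaldehyde | COc1ccc(C=O)cc1OCc1ccccc1 | starting material
3 | 3,4-dibromo-2-furyllithium | [Li]c1occ(Br)c1Br | intermediate
4 | (3,4-dibromofuran-2-yl)[3-(benzyloxy)-4-methoxyphenyl]methanol, racemic | OC(c1occ(Br)c1Br)c1ccc(OC)c(OCc2ccccc2)c1 | intermediate
5 | 2-[3-(benzyloxy)-4-methoxyphenyl]-4,5-dibromo-6-hydroxy-2H-pyran-3(6H)-one, racemic mixture of diastereomers | OC1OC(c2ccc(OC)c(OCc3ccccc3)c2)C(=O)C(Br)=C1Br | intermediate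
6 | 2-[3-(benzyloxy)-4-methoxyphenyl]-4,5-dibromo-3-hydroxypyrylium hydrogen sulfate | Oc1c(-c2ccc(OC)c(OCc3ccccc3)c2)[o+]cc(Br)c1Br.OS(=O)(=O)[O-] | intermediate
7 | 2-[3-(benzyloxy)-4-methoxyphenyl]-5-bromo-3-hydroxy-4H-pyran-4-one | Oc1c(-c2ccc(OC)c(OCc3ccccc3)c2)occ(Br)c1=O | intermediate
8 | 2-[3-(benzyloxy)-4-methoxyphenyl]-5-bromo-4-oxo-4H-pyran-3-yl pivalate | CC(C)(C)C(=O)Oc1c(-c2ccc(OC)c(OCc3ccccc3)c2)occ(Br)c1=O | intermediate
9 | methyl (E)-3-methoxybut-2-enoate | CO/C(C)=C/C(=O)OC | starting material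
10 | lithium (1E)-1,3-dimethoxybuta-1,3-dien-1-olate (dienolate of 9) | C=C(OC)/C=C(/OC)[O-].[Li+] | intermediate
11 | (1Z)-1,3-dimethoxy-1-(trimethylsilyloxy)buta-1,3-diene (Brassard diene) | C=C(OC)/C=C(/OC)O[Si](C)(C)C | intermediate
12 | 2-[3-(benzyloxy)-4-methoxyphenyl]-5-bromo-3-(pivaloyloxy)-4-(trimethylsilyloxy)pyrylium triflate | CC(C)(C)C(=O)Oc1c(-c2ccc(OC)c(OCc3ccccc3)c2)[o+]cc(Br)c1O[Si](C)(C)C.[O-]S(=O)(=O)C(F)(F)F | intermediate
13 | methyl (2E)-4-{6-[3-(benzyloxy)-4-methoxyphenyl]-3-bromo-5-(pivaloyloxy)-4-(trimethylsilyloxy)-2H-pyran-2-yl}-3-methoxybut-2-enoate, racemic | COC(=O)/C=C(/OC)CC1OC(c2ccc(OC)c(OCc3ccccc3)c2)=C(OC(=O)C(C)(C)C)C(O[Si](C)(C)C)=C1Br | intermediate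
14 | methyl (2E)-4-{6-[3-(benzyloxy)-4-methoxyphenyl]-3-bromo-4-oxo-5-(pivaloyloxy)-3,4-dihydro-2H-pyran-2-yl}-3-methoxybut-2-enoate, racemic mixture of diastereomers | COC(=O)/C=C(/OC)CC1OC(c2ccc(OC)c(OCc3ccccc3)c2)=C(OC(=O)C(C)(C)C)C(=O)C1Br | intermediate
15 | methyl (2E)-4-{6-[3-(benzyloxy)-4-methoxyphenyl]-4-oxo-5-(pivaloyloxy)-4H-pyran-2-yl}-3-methoxybut-2-enoate | COC(=O)/C=C(/OC)Cc1cc(=O)c(OC(=O)C(C)(C)C)c(-c2ccc(OC)c(OCc3ccccc3)c2)o1 | intermediate
16 | 2-[3-(benzyloxy)-4-methoxyphenyl]-5-hydroxy-7-methoxy-4-oxo-4H-chromen-3-yl pivalate | COc1cc(O)c2c(=O)c(OC(=O)C(C)(C)C)c(-c3ccc(OC)c(OCc4ccccc4)c3)oc2c1 | intermediate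
17 | 2-[3-(benzyloxy)-4-methoxyphenyl]-3,5-dihydroxy-7-methoxy-4H-chromen-4-one | COc1cc(O)c2c(=O)c(O)c(-c3ccc(OC)c(OCc4ccccc4)c3)oc2c1 | intermediate
18 | triethylammonium 2-[3-(benzyloxy)-4-methoxyphenyl]-5-hydroxy-7-methoxy-4-oxo-4H-chromen-3-yl sulfate | COc1cc(O)c2c(=O)c(OS(=O)(=O)[O-])c(-c3ccc(OC)c(OCc4ccccc4)c3)oc2c1.CC[NH+](CC)CC | intermediate
19 | triethylammonium 5-hydroxy-2-(3-hydroxy-4-methoxyphenyl)-7-methoxy-4-oxo-4H-chromen-3-yl sulfate | COc1cc(O)c2c(=O)c(OS(=O)(=O)[O-])c(-c3ccc(OC)c(O)c3)oc2c1.CC[NH+](CC)CC | intermediate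
20 | ombuin 3-O-sulfate | COc1cc(O)c2c(=O)c(OS(=O)(=O)O)c(-c3ccc(OC)c(O)c3)oc2c1 | target

**Step count**
Total steps: 9. Longest linear sequence: 8 steps (steps 1–4 and 6–9); step 5 is the side branch.

**Steps most likely to fail**

Step 6. The diene may be consumed by silyl transfer or protonation before it reaches C6. Bromine may be stripped by halophilic attack. The open-chain adduct may also open ring C by retro-oxa-Michael reaction instead of closing ring A.
The fallback buys ring A instead of building it. It sets out from 2 and comes back at 17.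
- Commercial 2',6'-dihydroxy-4'-methoxyacetophenone is mono-protected (MOMCl, i-Pr2NEt, CH2Cl2) to 1-[2-hydroxy-4-methoxy-6-(methoxymethoxy)phenyl]ethanone F1.
- Claisen–Schmidt condensation with 2 (KOH, EtOH) gives (E)-3-[3-(benzyloxy)-4-methoxyphenyl]-1-[2-hydroxy-4-methoxy-6-(methoxymethoxy)phenyl]prop-2-en-1-one F2.
- Algar–Flynn–Oyamada oxidation (30% H2O2, aq NaOH, MeOH) gives 2-[3-(benzyloxy)-4-methoxyphenyl]-3-hydroxy-7-methoxy-5-(methoxymethoxy)-4H-chromen-4-one F3.
- HCl in MeOH removes the acetal and gives 17.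

Step 3. Water may displace the C5 bromine by conjugate addition–elimination on the enone before the pyrylium ion forms, or the hemiacetal may fragment in hot acid.
The fallback carries only the one bromine that the hydrolysis needs and installs the second one late. It sets out from 2 and comes back at 8.
- Commercial 3-bromofuran is lithiated at C2 (LDA, THF, −78 °C) and added to 2 to give (3-bromofuran-2-yl)[3-(benzyloxy)-4-methoxyphenyl]methanol F4.
- mCPBA gives 2-[3-(benzyloxy)-4-methoxyphenyl]-4-bromo-6-hydroxy-2H-pyran-3(6H)-one F5.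
- The same aqueous acid treatment gives 2-[3-(benzyloxy)-4-methoxyphenyl]-3-hydroxy-4H-pyran-4-one F6.
- Pivaloylation gives 2-[3-(benzyloxy)-4-methoxyphenyl]-4-oxo-4H-pyran-3-yl pivalate F7.
- Addition of Br2 across C5=C6 in CH2Cl2 at −40 °C, followed by Et3N-induced elimination, gives 8. This is the way chromone is turned into 3-bromochromone, and the low temperature holds back substitution on ring B.

Step 8. Transfer of SO3 may stall at the hydrogen-bonded 3-hydroxyl or spill over to the 5-hydroxyl, and the ionic product may lose sulfate during purification.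
The fallback uses a neutral, chromatographable sulfate diester. It sets out from 17 and comes back at 20.
- Treating 17 with 2,2,2-trichloroethyl chlorosulfate (Et3N, DMAP, THF) gives 2-[3-(benzyloxy)-4-methoxyphenyl]-5-hydroxy-7-methoxy-4-oxo-4H-chromen-3-yl 2,2,2-trichloroethyl sulfate F8.
- Transfer hydrogenolysis (10% Pd/C, HCO2NH4, MeOH) removes the trichloroethyl and benzyl groups together and gives ammonium 5-hydroxy-2-(3-hydroxy-4-methoxyphenyl)-7-methoxy-4-oxo-4H-chromen-3-yl sulfate F9.
- Cold cation exchange (Dowex 50W-X8, H+ form) gives 20.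

**Further compounds**
F1 | step 6 | 1-[2-hydroxy-4-methoxy-6-(methoxymethoxy)phenyl]ethanone | CC(=O)c1c(O)cc(OC)cc1OCOC
F2 | step 6 | (E)-3-[3-(benzyloxy)-4-methoxyphenyl]-1-[2-hydroxy-4-methoxy-6-(methoxymethoxy)phenyl]prop-2-en-1-one | COCOc1cc(OC)cc(O)c1C(=O)/C=C/c1ccc(OC)c(OCc2ccccc2)c1
F3 | step 6 | 2-[3-(benzyloxy)-4-methoxyphenyl]-3-hydroxy-7-methoxy-5-(methoxymethoxy)-4H-chromen-4-one | COCOc1cc(OC)cc2oc(-c3ccc(OC)c(OCc4ccccc4)c3)c(O)c(=O)c12
F4 | step 3 | (3-bromofuran-2-yl)[3-(benzyloxy)-4-methoxyphenyl]methanol, racemic | OC(c1occc1Br)c1ccc(OC)c(OCc2ccccc2)c1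
F5 | step 3 | 2-[3-(benzyloxy)-4-methoxyphenyl]-4-bromo-6-hydroxy-2H-pyran-3(6H)-one, racemic mixture of diastereomers | OC1OC(c2ccc(OC)c(OCc3ccccc3)c2)C(=O)C(Br)=C1
F6 | step 3 | 2-[3-(benzyloxy)-4-methoxyphenyl]-3-hydroxy-4H-pyran-4-one | Oc1c(-c2ccc(OC)c(OCc3ccccc3)c2)occc1=O
F7 | step 3 | 2-[3-(benzyloxy)-4-methoxyphenyl]-4-oxo-4H-pyran-3-yl pivalate | CC(C)(C)C(=O)Oc1c(-c2ccc(OC)c(OCc3ccccc3)c2)occc1=O
F8 | step 8 | 2-[3-(benzyloxy)-4-methoxyphenyl]-5-hydroxy-7-methoxy-4-oxo-4H-chromen-3-yl 2,2,2-trichloroethyl sulfate | COc1cc(O)c2c(=O)c(OS(=O)(=O)OCC(Cl)(Cl)Cl)c(-c3ccc(OC)c(OCc4ccccc4)c3)oc2c1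
F9 | step 8 | ammonium 5-hydroxy-2-(3-hydroxy-4-methoxyphenyl)-7-methoxy-4-oxo-4H-chromen-3-yl sulfate | COc1cc(O)c2c(=O)c(OS(=O)(=O)[O-])c(-c3ccc(OC)c(O)c3)oc2c1.[NH4+]
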